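Quinone ring numbered C1(=O) flanked by C2(OMe) and C6(OMe), then C3(H), C4(=O), C5(side chain). The route rests on cutting the C5–CH2 bond. The aryl ketone carbon is the third carbon out from C5 (C5–CH2–CH2–C(=O)Ar), so the chain is a ring-opened 1-(3,4-dimethoxyphenyl)cyclopropan-1-ol. The remaining ring is 2,6-dimethoxy-1,4-benzoquinone, whose C3–H and C5–H are interchanged by the ring's mirror plane. In one operation, AgNO3/K2S2O8 oxidation opens the cyclopropanol to a β-keto alkyl radical, which alkylates the quinone C–H, and the quinone oxidation level is restored. The precursor is the unprotected arylcyclopropanol, one Kulinkovich step from methyl 3,4-dimethoxybenzoate.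

Key step: step 2

Remark on the chemistry: the target (C19H20O7) has no stereocentre, so no stereocontrol is needed. The cyclopropanol is used with its O–H free, because the O–H is the site of oxidation. Ti(OiPr)4 is taken in stoichiometric amount for the electron-rich aromatic ester.

Step 1
Reactants: 1 methyl 3,4-dimethoxybenzoate; 2 ethylmagnesium bromide
Product: 3 1-(3,4-dimethoxyphenyl)cyclopropan-1-ol
Conditions: Ti(OiPr)4 (1.0 equiv), EtMgBr (3.0 equiv, added over 1–2 h), THF, 0 °C to rt; then sat. aq NH4Cl, 0 °C; chromatography on Et3N-deactivated silica; used promptly
Reagents that add atoms: ethylmagnesium bromide, CC[Mg]Br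
Why: Kulinkovich cyclopropanation, in which a titanacyclopropane made in the flask from Ti(OiPr)4 and two EtMgBr (with loss of ethane) acts as a 1,2-dicarbanion equivalent that adds twice to the ester carbonyl and expels methoxide; the aryl methyl ethers are inert, no stereocentre is formed, and the mild NH4Cl quench should keep the acid- and base-sensitive cyclopropanol from opening to the ethyl ketone.

Step 2
Reactants: 3 1-(3,4-dimethoxyphenyl)cyclopropan-1-ol; 4 2,6-dimethoxy-1,4-benzoquinone
Product: 7 evelynin, via beta-keto alkyl radical 5 (not isolated), via quinone adduct radical 6 (not isolated)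
Conditions: 4 (2.0 equiv), AgNO3 (20 mol%), K2S2O8 (3.0 equiv), CH2Cl2/H2O (1:1), rt; 3 added slowly
Reagents that add atoms: none
Why: Divalent silver, generated from AgNO3 by K2S2O8, removes one electron from the cyclopropanol O–H of 3, and release of ring strain cleaves a C–C bond of the three-membered ring to give the primary β-keto alkyl radical 5. This nucleophilic radical adds to an unsubstituted ring carbon of the electron-poor quinone 4 (new C5–CH2 bond) to give adduct radical 6, which is oxidised by divalent silver or persulfate and loses the C5 proton, so the quinone is regenerated without a separate reoxidation. The closest known reaction type is the silver-catalysed, persulfate-driven oxidative ring opening of cyclopropanols with capture of the β-keto radical by quinones, a relative of Minisci-type and decarboxylative radical alkylation. No ring is closed and no stereocentre is created, since the sp3 carbon of 6 returns to sp2. Site selectivity is secured by the substrate itself, because C3 and C5 of 4 are exchanged by the mirror plane through C1 and C4 and the methoxy-bearing carbons C2 and C6 are blocked; mono-alkylation should be favoured by the excess of 4 and by the steric and electronic deactivation of the remaining C3–H in 7. Chemoselectivity rests on the strained alcohol being oxidised much faster than the veratryl ring, which is further deactivated by the acyl group once the ring has opened.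

Compound list
1 | methyl 3,4-dimethoxybenzoate | COC(=O)c1ccc(OC)c(OC)c1 | starting material
2 | ethylmagnesium bromide | CC[Mg]Br | starting material
3 | 1-(3,4-dimethoxyphenyl)cyclopropan-1-ol | COc1ccc(C2(O)CC2)cc1OC | intermediate
4 | 2,6-dimethoxy-1,4-benzoquinone (2,6-dimethoxycyclohexa-2,5-diene-1,4-dione) | COC1=CC(=O)C=C(OC)C1=O | starting material
5 | 3-(3,4-dimethoxyphenyl)-3-oxopropyl radical (beta-keto alkyl radical, not isolated) | [CH2]CC(=O)c1ccc(OC)c(OC)c1 | intermediate
6 | quinone adduct radical (2,6-dimethoxycyclohex-2-ene-1,4-dione ring with sp3 C5 bearing H and the 3-(3,4-dimethoxyphenyl)-3-oxopropyl chain, radical centre at C6; racemic at C5, not isolated) | COC1=CC(=O)C(CCC(=O)c2ccc(OC)c(OC)c2)[C](OC)C1=O | intermediate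
7 | evelynin, 2,6-dimethoxy-1,4-benzoquinone carrying the 3-(3,4-dimethoxyphenyl)-3-oxopropyl chain at C5 (locant 3 by lowest-locant rules) | COC1=CC(=O)C(CCC(=O)c2ccc(OC)c(OC)c2)=C(OC)C1=O | target

Total step count: 2
Longest linear sequence: 2 steps (1 → 3 → 7); quinone 4 is commercial and enters at step 2.

Steps most likely to fail (the route has only two steps, so both are ranked):

1. Step 2. The risks are a second alkylation at the remaining C3–H of the product, non-productive consumption of the cyclopropanol (isomerisation to the ethyl ketone, radical dimerisation or hydrogen abstraction before capture), and oxidative attack on the electron-rich aryl ring. The fallback sets out from cyclopropanol 3, forms the same C–C bond by two-electron chemistry and reveals the quinone last. Commercial 1,2,3,5-tetramethoxybenzene F1 would be brominated at one of its two equivalent free positions (NBS, MeCN, 0 °C) to give 1-bromo-2,3,4,6-tetramethoxybenzene F2. A palladium-catalysed ring-opening cross-coupling of 3 with F2 through the palladium homoenolate (Pd(OAc)2, XPhos, Cs2CO3, toluene, 80 °C) should give 1-(3,4-dimethoxyphenyl)-3-(2,3,4,6-tetramethoxyphenyl)propan-1-one F3. Oxidative demethylation of F3 with (NH4)2Ce(NO3)6 in MeCN/H2O at 0 °C can form a para-quinone only across the single para pair of methoxy carbons of the tetramethoxy ring (C3 and C6, counting the chain carbon as C1). This gives the 2,6-dimethoxyquinone pattern and comes back to the route at evelynin 7.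

2. Step 1. The risks are direct double addition of EtMgBr to the ester outrunning the titanium-mediated cyclopropanation, and ring opening of the electron-rich cyclopropanol to the ethyl ketone during work-up or chromatography. The fallback dispenses with the cyclopropanol. It sets out from quinone 4 and uses commercial 4-(3,4-dimethoxyphenyl)-4-oxobutanoic acid F4 as the radical source. Silver-catalysed oxidative decarboxylation (AgNO3 cat., (NH4)2S2O8, MeCN/H2O, 65 °C; Kochi–Minisci-type decarboxylative alkylation of quinones) should generate the same radical 5 from the carboxylate, and addition to 4 with reoxidation comes back to the route at evelynin 7.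

Further compounds
F1 | step 2 | 1,2,3,5-tetramethoxybenzene | COc1cc(OC)c(OC)c(OC)c1
F2 | step 2 | 1-bromo-2,3,4,6-tetramethoxybenzene | COc1cc(OC)c(Br)c(OC)c1OC
F3 | step 2 | 1-(3,4-dimethoxyphenyl)-3-(2,3,4,6-tetramethoxyphenyl)propan-1-one | COc1cc(OC)c(CCC(=O)c2ccc(OC)c(OC)c2)c(OC)c1OC
F4 | step 1 | 4-(3,4-dimethoxyphenyl)-4-oxobutanoic acid | COc1ccc(C(=O)CCC(=O)O)cc1OC
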